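**Strategy.** Everything rests on the C3–C1′ bond. It ties the secondary allylic carbon C1′ of the cyclohexene ring to C3 of the pyrone ring, the central carbon of the malonyl-type unit C2–C3–C4. This is the pattern a Wolff 1,2-shift leaves. Irradiation of a 2-diazo-3-oxo ester that carries the terpene on its ketone carbon moves C1′ onto the diazo carbon with retention. The ketene then C-acylates the benzalacetone enolate (C4–C5), so one operation assembles the whole open-chain pyrone. The precursor derives from (S)-limonene through a suprafacial [2,3]-Wittig–Still shift. Its ester is methyl, so the ring is closed with base and the acid-sensitive C2′=C3′ alkene is spared.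

Key step: step 10

Assumption: primed locants are those of the cyclohexenyl substituent (C1′ on pyrone C3, C6′ bearing isopropyl). Compounds 1–10 are discussed with p-menthane locants (C1 methyl-bearing, C4 isopropyl-bearing), so p-menthane C3 becomes C1′ and C4 becomes C6′.

Step 1
Reactants: 1 (S)-limonene
Product: 2 (4S)-1-methyl-4-(propan-2-yl)cyclohex-1-ene
Conditions: H2 (1 atm), RhCl(PPh3)3 (cat.), toluene–EtOH, rt
Reagents that add atoms: none
Why: Homogeneous catalytic hydrogenation reduces the unhindered 1,1-disubstituted side-chain alkene far faster than the trisubstituted ring alkene and leaves the C4 stereocentre untouched.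

Step 2
Reactants: 2 (4S)-1-methyl-4-(propan-2-yl)cyclohex-1-ene
Product: 3 (4S)-1-methyl-4-(propan-2-yl)-7-oxabicyclo[4.1.0]heptane as the mixture of both epoxide diastereomers
Conditions: mCPBA, CH2Cl2, 0 °C
Reagents that add atoms: 3-chloroperoxybenzoic acid (mCPBA), OOC(=O)c1cccc(Cl)c1
Why: Prilezhaev epoxidation of the only alkene, in which the remote C4 isopropyl group exerts almost no facial bias, so both diastereomers are expected in similar amounts and are carried on together.

Step 3
Reactants: 3 epoxide mixture
Product: 4 (1S,4S,6R)-1-methyl-4-(propan-2-yl)-7-oxabicyclo[4.1.0]heptane (oxygen anti to isopropyl)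
Conditions: pyrrolidine, H2O, reflux; then distillation
Reagents that add atoms: none
Why: Kinetic separation under the Fürst–Plattner rule, well known for the limonene oxides: only the diastereomer with oxygen syn to isopropyl can be opened at secondary C2 through a chair-like trans-diaxial transition state with equatorial isopropyl, so it alone is aminolysed to an involatile basic amino alcohol and 4 is recovered unchanged.

Step 4
Reactants: 4 anti epoxide
Product: 7 (1S,4R)-1-methyl-4-(propan-2-yl)cyclohex-2-en-1-ol, via hydroxy selenide 5 (not isolated), via selenoxide 6 (not isolated)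
Conditions: PhSeSePh, NaBH4, EtOH, reflux; then 30% H2O2, pyridine, THF, 0 °C → rt
Reagents that add atoms: none
Why: Organoselenium epoxide-to-allylic-alcohol transposition, in which the soft selenolate attacks secondary C2 by SN2 with inversion (tertiary C1 is closed to it, and the diequatorial opening costs only rate, hence reflux), the C1–O bond keeps its configuration anti to isopropyl, and the selenoxide can only syn-eliminate towards C3 because C1 bears no hydrogen.

Step 5
Reactants: 7 (1S,4R)-1-methyl-4-(propan-2-yl)cyclohex-2-en-1-ol; 8 tributyl(iodomethyl)stannane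
Product: 9 tributyl({[(1S,4R)-1-methyl-4-(propan-2-yl)cyclohex-2-en-1-yl]oxy}methyl)stannane
Conditions: KH, 18-crown-6 (cat.), THF, 0 °C → rt
Reagents that add atoms: none
Why: Williamson etherification of the potassium alkoxide with an unhindered, highly SN2-reactive primary iodide, the standard entry to Wittig–Still substrates that also serves tertiary allylic alcohols and touches no stereocentre.

Step 6
Reactants: 9 stannylmethyl ether
Product: 11 [(1R,6R)-3-methyl-6-(propan-2-yl)cyclohex-2-en-1-yl]methanol, via lithiomethyl ether 10 (not isolated)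
Conditions: n-BuLi, THF, −78 °C; then H2O
Reagents that add atoms: none
Why: Tin–lithium exchange releases an unstabilised α-alkoxy carbanion that undergoes the concerted suprafacial [2,3]-Wittig–Still rearrangement, in which the CH2 tethered to the C1 oxygen can reach C3 only on the face that oxygen occupies, opposite to isopropyl, which sets C1′ as R (trans to C6′) and moves the alkene to C2′=C3′.

Step 7
Reactants: 11 homoallylic alcohol
Product: 13 (1R,6R)-3-methyl-6-(propan-2-yl)cyclohex-2-ene-1-carboxylic acid, via aldehyde 12 (not isolated)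
Conditions: TEMPO (cat.), PhI(OAc)2, MeCN–H2O, rt
Reagents that add atoms: water, O
Why: Oxoammonium-mediated oxidation takes the primary alcohol through the aldehyde hydrate to the acid under weakly acidic, metal-free conditions that neither attack the trisubstituted alkene nor enolise C1′.

Step 8
Reactants: 13 carboxylic acid; 14 potassium 3-methoxy-3-oxopropanoate (methyl potassium malonate)
Product: 16 methyl 3-[(1R,6R)-3-methyl-6-(propan-2-yl)cyclohex-2-en-1-yl]-3-oxopropanoate, via acyl imidazolide 15 (not isolated)
Conditions: CDI, THF, rt; then 14 + MgCl2 (premixed in THF, 50 °C), rt; cold 0.5 M HCl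
Reagents that add atoms: none
Why: Masamune–Brooks homologation, in which the magnesium malonate half-ester chelate is C-acylated by the imidazolide and decarboxylates under essentially neutral conditions, so the β,γ-alkene does not slip into conjugation and C1′ is not epimerised.

Step 9
Reactants: 16 β-keto ester
Product: 17 methyl 2-diazo-3-[(1R,6R)-3-methyl-6-(propan-2-yl)cyclohex-2-en-1-yl]-3-oxopropanoate
Conditions: p-ABSA, Et3N, MeCN, 0 °C → rt
Reagents that add atoms: 4-acetamidobenzenesulfonyl azide (p-ABSA), CC(=O)Nc1ccc(cc1)S(=O)(=O)N=[N+]=[N-]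
Why: Regitz diazo transfer to the activated methylene, where the amine deprotonates only the carbon between the two carbonyls and so shields the C1′–H.

Step 10
Reactants: 17 diazo keto ester; 18 (E)-4-phenylbut-3-en-2-one
Product: 21 methyl (6E)-2-[(1R,6R)-3-methyl-6-(propan-2-yl)cyclohex-2-en-1-yl]-3,5-dioxo-7-phenylhept-6-enoate (mixture at C2), via ketene 19 (not isolated), via lithium enolate 20 (not isolated)
Conditions: 17: hν (254 nm, quartz), Et2O, −78 °C; 18: LiN(SiMe3)2, THF, −78 °C; ketene solution cannulated onto the enolate in the dark, −78 → −20 °C; AcOH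
Reagents that add atoms: none
Why: Excitation of the diazo dicarbonyl chromophore expels N2 while the C1′–C(=O) bond, antiperiplanar to the departing N2 in the s-Z rotamer, shifts with its electron pair to the diazo carbon (photochemical Wolff rearrangement), so C3–C1′ forms with retention at C1′ and gives methoxycarbonyl ketene 19, whose carbonyl carbon is then attacked by the CH2 terminus of 20 to form C4–C5. The closest known chemistry is the photo-Wolff rearrangement of 2-diazo-3-oxo esters to alkoxycarbonyl ketenes, which persist at low temperature when the second substituent is bulky, joined to the Claisen-type C-acylation of lithium enolates by ketenes. No ring is closed, C1′ and C6′ are carried through unchanged, and the only new stereocentre, C2 of 21, is uncontrolled and irrelevant because it becomes sp2 C3 of the pyrone. Carbon rather than methoxy migration is required and follows from the ketone acyl group being the aligned one and lacking ester resonance, while light is used in place of a copper or rhodium carbenoid because a carbenoid would attack the β,γ-alkene C2′=C3′ (cyclopropanation or vinylogous Wolff pathway). C- rather than O-acylation is required and is favoured by the unhindered enolate carbon, the contact ion pair in ethereal solvent, lithium bridging to the small methyl ester that flanks the in-plane trajectory to the ketene carbon, and irreversible collapse to the chelated diketonate. Irradiation is complete before the solutions are combined, so the styryl chromophore never sees light, and LiN(SiMe3)2 leaves only a non-nucleophilic amine beside the ketene.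

Step 11
Reactants: 21 3,5-dioxo ester
Product: 22 4-hydroxy-3-[(1R,6R)-3-methyl-6-(propan-2-yl)cyclohex-2-en-1-yl]-6-[(E)-2-phenylethenyl]-2H-pyran-2-one
Conditions: DBU, toluene, 60 °C; then cold aq. citric acid
Reagents that add atoms: none
Why: Base-mediated lactonisation of a 3,5-dioxo ester, in which the C5 enolate oxygen attacks the methyl ester (6-exo-trig), methoxide leaves and the pyronate anion acts as a thermodynamic sink that drains reversible oxa-Michael side equilibria, while no acid strong enough to protonate C2′=C3′ next to the enolic 4-OH is ever present.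

**Compound list**

1 | (S)-limonene, (4S)-1-methyl-4-(prop-1-en-2-yl)cyclohex-1-ene | CC1=CC[C@@H](C(C)=C)CC1 | starting material
2 | (4S)-1-methyl-4-(propan-2-yl)cyclohex-1-ene | CC1=CC[C@@H](C(C)C)CC1 | intermediate
3 | (4S)-1-methyl-4-(propan-2-yl)-7-oxabicyclo[4.1.0]heptane, both epoxide diastereomers | CC12OC1C[C@@H](C(C)C)CC2 | intermediate
4 | (1S,4S,6R)-1-methyl-4-(propan-2-yl)-7-oxabicyclo[4.1.0]heptane, oxygen anti to isopropyl | C[C@@]12O[C@@H]1C[C@@H](C(C)C)CC2 | intermediate
5 | (1S,2S,4S)-1-methyl-2-(phenylselanyl)-4-(propan-2-yl)cyclohexan-1-ol | C[C@@]1(O)[C@@H]([Se]c2ccccc2)C[C@@H](C(C)C)CC1 | intermediate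
6 | (1S,2S,4S)-2-(benzeneseleninyl)-1-methyl-4-(propan-2-yl)cyclohexan-1-ol, mixture at selenium | C[C@@]1(O)[C@@H]([Se](=O)c2ccccc2)C[C@@H](C(C)C)CC1 | intermediate
7 | (1S,4R)-1-methyl-4-(propan-2-yl)cyclohex-2-en-1-ol, hydroxyl trans to isopropyl | C[C@@]1(O)C=C[C@@H](C(C)C)CC1 | intermediate
8 | tributyl(iodomethyl)stannane | CCCC[Sn](CCCC)(CCCC)CI | starting material
9 | tributyl({[(1S,4R)-1-methyl-4-(propan-2-yl)cyclohex-2-en-1-yl]oxy}methyl)stannane | C[C@@]1(OC[Sn](CCCC)(CCCC)CCCC)C=C[C@@H](C(C)C)CC1 | intermediate
10 | {[(1S,4R)-1-methyl-4-(propan-2-yl)cyclohex-2-en-1-yl]oxy}methyllithium | C[C@@]1(OC[Li])C=C[C@@H](C(C)C)CC1 | intermediate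
11 | [(1R,6R)-3-methyl-6-(propan-2-yl)cyclohex-2-en-1-yl]methanol | CC1=C[C@H](CO)[C@@H](C(C)C)CC1 | intermediate
12 | (1R,6R)-3-methyl-6-(propan-2-yl)cyclohex-2-ene-1-carbaldehyde | CC1=C[C@H](C=O)[C@@H](C(C)C)CC1 | intermediate
13 | (1R,6R)-3-methyl-6-(propan-2-yl)cyclohex-2-ene-1-carboxylic acid | CC1=C[C@H](C(=O)O)[C@@H](C(C)C)CC1 | intermediate
14 | potassium 3-methoxy-3-oxopropanoate | [K+].[O-]C(=O)CC(=O)OC | starting material
15 | (1H-imidazol-1-yl)[(1R,6R)-3-methyl-6-(propan-2-yl)cyclohex-2-en-1-yl]methanone | CC1=C[C@H](C(=O)n2ccnc2)[C@@H](C(C)C)CC1 | intermediate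
16 | methyl 3-[(1R,6R)-3-methyl-6-(propan-2-yl)cyclohex-2-en-1-yl]-3-oxopropanoate | CC1=C[C@H](C(=O)CC(=O)OC)[C@@H](C(C)C)CC1 | intermediate
17 | methyl 2-diazo-3-[(1R,6R)-3-methyl-6-(propan-2-yl)cyclohex-2-en-1-yl]-3-oxopropanoate | CC1=C[C@H](C(=O)C(=[N+]=[N-])C(=O)OC)[C@@H](C(C)C)CC1 | intermediate
18 | (E)-4-phenylbut-3-en-2-one | CC(=O)/C=C/c1ccccc1 | starting material
19 | methyl 2-[(1R,6R)-3-methyl-6-(propan-2-yl)cyclohex-2-en-1-yl]-3-oxoprop-2-enoate (ketene) | CC1=C[C@H](C(=C=O)C(=O)OC)[C@@H](C(C)C)CC1 | intermediate
20 | lithium (3E)-4-phenylbuta-1,3-dien-2-olate | [Li]OC(=C)/C=C/c1ccccc1 | intermediate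
21 | methyl (6E)-2-[(1R,6R)-3-methyl-6-(propan-2-yl)cyclohex-2-en-1-yl]-3,5-dioxo-7-phenylhept-6-enoate, mixture at C2 | CC1=C[C@H](C(C(=O)OC)C(=O)CC(=O)/C=C/c2ccccc2)[C@@H](C(C)C)CC1 | intermediate
22 | 4-hydroxy-3-[(1R,6R)-3-methyl-6-(propan-2-yl)cyclohex-2-en-1-yl]-6-[(E)-2-phenylethenyl]-2H-pyran-2-one | CC1=C[C@H](c2c(O)cc(/C=C/c3ccccc3)oc2=O)[C@@H](C(C)C)CC1 | target

Total step count: 11. Longest linear sequence: 11 steps, from 1 to 22.

**Steps most likely to fail**

**1. Step 10.**
- What may go wrong: the ketene may be consumed by O-acylation of the enolate, or by oligomerisation before the two solutions meet.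
- Fallback: it separates the rearrangement from the carbon–carbon bond formation and sets out from 17. The same irradiation is run, and ketene 19 is quenched in the dark with pentafluorophenol. This is heteroatom capture, the well-trodden variant. It gives the isolable acyl donor 1-methyl 3-(pentafluorophenyl) 2-[(1R,6R)-3-methyl-6-(propan-2-yl)cyclohex-2-en-1-yl]propanedioate F1.
- Return to the route: F1 then C-acylates 18 under soft enolisation (MgBr2·OEt2, iPr2NEt, CH2Cl2) and comes back at 21.

**2. Step 4.**
- What may go wrong: opening of the epoxide through a non-chair transition state may be sluggish. It may also be eroded by attack at C1 or by solvolysis.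
- Fallback: it avoids epoxide opening altogether and sets out from 2. Upjohn dihydroxylation (OsO4 cat., NMO, acetone–H2O) should give two cis-diols. The diol (1S,2R,4S)-1-methyl-4-(propan-2-yl)cyclohexane-1,2-diol F2, with both hydroxyls anti to isopropyl, is separated by chromatography from (1R,2S,4S)-1-methyl-4-(propan-2-yl)cyclohexane-1,2-diol F3.
- Return to the route: selective mesylation of the secondary hydroxyl (MsCl, pyridine, 0 °C) gives (1R,2S,5S)-2-hydroxy-2-methyl-5-(propan-2-yl)cyclohexyl methanesulfonate F4. Its leaving group is axial and antiperiplanar to the axial C3–H in the chair with equatorial isopropyl. E2 elimination (DBU, toluene, reflux) can therefore only give the C2=C3 alkene, and the sequence comes back at 7.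

**3. Step 6.**
- What may go wrong: the carbanion may divert into a [1,2]-shift or be protonated before it rearranges. The hindered alkoxide may also resist etherification in step 5.
- Fallback: it is tin-free and sets out from 7. Heating with N,N-dimethylformamide dimethyl acetal (xylene, 140 °C, methanol distilled off) generates an alkoxy(amino)carbene. This carbene undergoes a suprafacial [2,3] shift with the same facial logic and gives (1R,6R)-N,N,3-trimethyl-6-(propan-2-yl)cyclohex-2-ene-1-carboxamide F5.
- Return to the route: Cp2Zr(H)Cl (THF, rt) reduces the amide to aldehyde 12. Pinnick oxidation (NaClO2, NaH2PO4, 2-methylbut-2-ene, t-BuOH–H2O) then comes back at 13.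

**Further compounds**

F1 | step 10 | 1-methyl 3-(pentafluorophenyl) 2-[(1R,6R)-3-methyl-6-(propan-2-yl)cyclohex-2-en-1-yl]propanedioate, mixture at C2 | CC1=C[C@H](C(C(=O)OC)C(=O)Oc2c(F)c(F)c(F)c(F)c2F)[C@@H](C(C)C)CC1
F2 | step 4 | (1S,2R,4S)-1-methyl-4-(propan-2-yl)cyclohexane-1,2-diol | C[C@@]1(O)[C@H](O)C[C@@H](C(C)C)CC1
F3 | step 4 | (1R,2S,4S)-1-methyl-4-(propan-2-yl)cyclohexane-1,2-diol | C[C@]1(O)[C@@H](O)C[C@@H](C(C)C)CC1
F4 | step 4 | (1R,2S,5S)-2-hydroxy-2-methyl-5-(propan-2-yl)cyclohexyl methanesulfonate | C[C@@]1(O)[C@H](OS(C)(=O)=O)C[C@@H](C(C)C)CC1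
F5 | step 6 | (1R,6R)-N,N,3-trimethyl-6-(propan-2-yl)cyclohex-2-ene-1-carboxamide | CC1=C[C@H](C(=O)N(C)C)[C@@H](C(C)C)CC1
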